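**Retrosynthetic overview**

1. Numbering follows an isoflavone: pyranone O1, C2, C3, C4(=O); ring A C4a–C8a (5-OH, chroman O on C7, chroman CH2 on C8); ring B C1'–C6' (furan O on C2', chromene on C3'/C4', 5'-OH). The strategy rests on one feature: C2, C3 and the furan oxygen are the carbonyl carbon, the CH2 and the ring oxygen of a ring B benzofuran-2(3H)-one, whose carbonyl oxygen can become O1.
2. Key disconnection: C3–C4 and O1–C8a, giving the ring B lactone (phenol masked) and a ring A 2-fluoroaroyl chloride. The pyranone is closed last, by C-acylation of the lactone enolate followed by fluoride displacement.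
3. Ring B lactone: 2,5-dimethoxyphenol → 2,2-dimethylchromene (propargyl ether, Claisen) → 5,8-quinone → conjugate addition of an acetate ketene silyl acetal at C6 and lactonisation (this lactone is the later furan ring) → tetrahydropyranyl (THP) acetal.
4. Ring A chloride: 3-fluoro-5-methoxyphenol → ortho-prenylation between O and F → acid closure of the chroman → lithiation and carboxylation between F and OMe → acid chloride.
5. Ring order: chroman on ring A; chromene on ring B, then the lactone; pyranone; finally BCl3 frees 5-OH (chelated methyl ether) and 5'-OH (acetal).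

Key step: step 11

Remark: the THP ether on ring B brings in one acetal stereocentre, so those intermediates are racemic; the target has no stereocentre.

**Route**

Step 1
Reactants: 1 3-fluoro-5-methoxyphenol
Product: 2 1-fluoro-3-methoxy-5-(methoxymethoxy)benzene
Conditions: MOMCl, K2CO3, acetone, 0 °C → rt
Reagents that add atoms: chloromethyl methyl ether COCCl
Why: Williamson-type O-alkylation of the phenoxide by the reactive α-chloro ether gives the methoxymethyl ether, which serves both as protecting group and as the strongest ortho-director on the ring.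

Step 2
Reactants: 2 1-fluoro-3-methoxy-5-(methoxymethoxy)benzene; 3 prenyl bromide (1-bromo-3-methylbut-2-ene)
Product: 4 1-fluoro-5-methoxy-3-(methoxymethoxy)-2-(3-methylbut-2-en-1-yl)benzene
Conditions: n-BuLi, THF, −78 °C; CuBr·SMe2, −78 °C; 3, −78 °C → rt
Reagents that add atoms: none
Why: Directed ortho-metalation should take place at the C–H flanked by fluorine (acidifying) and the chelating OCH2OCH3 group rather than next to the weaker OMe director, and the derived arylcopper, which cannot lose LiF to an aryne, is allylated by prenyl bromide at its primary carbon (SN2-type allylic substitution).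

Step 3
Reactants: 4 1-fluoro-5-methoxy-3-(methoxymethoxy)-2-(3-methylbut-2-en-1-yl)benzene
Product: 6 5-fluoro-7-methoxy-2,2-dimethylchromane, via prenylphenol 5 (not isolated)
Conditions: 3 M HCl, MeOH, 50 °C; then p-TsOH·H2O (cat.), toluene, 80 °C
Reagents that add atoms: none
Why: Acid-catalysed acetal exchange removes the methoxymethyl group and the freed phenol then adds to the Markovnikov-protonated prenyl alkene (intramolecular hydroalkoxylation through the tertiary cation), which closes the 2,2-dimethylchroman.

Step 4
Reactants: 6 5-fluoro-7-methoxy-2,2-dimethylchromane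
Product: 7 5-fluoro-7-methoxy-2,2-dimethylchromane-6-carboxylic acid
Conditions: s-BuLi, TMEDA, THF, −78 °C; CO2; then 1 M HCl
Reagents that add atoms: carbon dioxide O=C=O
Why: Directed ortho-lithiation should occur at chroman C6, the only C–H flanked by fluorine and OMe and more acidic than C8 between OMe and the hindered ring oxygen, and the aryllithium, stable to LiF loss at −78 °C, is carboxylated by CO2.

Step 5
Reactants: 7 5-fluoro-7-methoxy-2,2-dimethylchromane-6-carboxylic acid
Product: 8 5-fluoro-7-methoxy-2,2-dimethylchromane-6-carbonyl chloride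
Conditions: (COCl)2, DMF (cat.), CH2Cl2, 0 °C → rt; used crude
Reagents that add atoms: oxalyl chloride ClC(=O)C(=O)Cl
Why: Vilsmeier-type activation by oxalyl chloride and catalytic DMF converts the acid into the acid chloride with gaseous by-products only, so the hindered chloride can be used without purification.

Step 6
Reactants: 9 2,5-dimethoxyphenol; 10 3-chloro-3-methylbut-1-yne
Product: 11 1,4-dimethoxy-2-[(2-methylbut-3-yn-2-yl)oxy]benzene
Conditions: K2CO3, KI, CuI (cat.), acetone, 55 °C
Reagents that add atoms: none
Why: Copper-assisted O-propargylation of the phenoxide by the tertiary propargylic chloride (SN1-like substitution through a copper acetylide) gives the aryl 1,1-dimethylpropargyl ether.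

Step 7
Reactants: 11 1,4-dimethoxy-2-[(2-methylbut-3-yn-2-yl)oxy]benzene
Product: 12 5,8-dimethoxy-2,2-dimethyl-2H-chromene
Conditions: N,N-diethylaniline, 180 °C
Reagents that add atoms: none
Why: Aromatic propargyl Claisen rearrangement to the only free ortho carbon, enolisation, 1,5-hydrogen shift and oxa-6π electrocyclisation of the resulting ortho-quinone methide should deliver the 2,2-dimethyl-2H-chromene.

Step 8
Reactants: 12 5,8-dimethoxy-2,2-dimethyl-2H-chromene
Product: 13 2,2-dimethyl-2H-chromene-5,8-dione
Conditions: (NH4)2Ce(NO3)6, MeCN/H2O, 0 °C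
Reagents that add atoms: water O
Why: Oxidative demethylation of the para-dimethoxyarene (two one-electron oxidations with attack of water at the ipso carbons) gives the para-quinone, and the styrene-type pyran double bond is oxidised less easily than the dimethoxyarene and should survive.

Step 9
Reactants: 13 2,2-dimethyl-2H-chromene-5,8-dione; 14 tert-butyl[(1-methoxyethenyl)oxy]dimethylsilane
Product: 17 lactone of (5,8-dihydroxy-2,2-dimethyl-2H-chromen-6-yl)acetic acid closed onto O5 (8-OH free), via silyl ether adduct 15 (not isolated), via hydroquinone ester 16 (not isolated)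
Conditions: Sc(OTf)3 (5 mol%), MeCN, −40 → 0 °C; then HF·pyridine, THF, 0 °C; then p-TsOH·H2O (cat.), toluene, 70 °C; under argon
Reagents that add atoms: none
Why: Mukaiyama–Michael addition, in which the ring oxygen on chromene C8a makes C5=O a vinylogous ester so that the ketene silyl acetal adds at C6 (β to the more electrophilic C8=O), is followed by aromatisation to the hydroquinone monosilyl ether, removal of silicon by fluoride and acid-catalysed transesterification of O5–H with the neighbouring ester to the five-membered lactone.

Step 10
Reactants: 17 lactone of (5,8-dihydroxy-2,2-dimethyl-2H-chromen-6-yl)acetic acid closed onto O5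
Product: 18 the same lactone with the 8-OH as its tetrahydropyran-2-yl ether (racemic at the acetal carbon)
Conditions: 3,4-dihydro-2H-pyran, pyridinium p-toluenesulfonate (cat.), CH2Cl2, rt
Reagents that add atoms: 3,4-dihydro-2H-pyran C1=COCCC1
Why: Acid-catalysed addition of the phenol to the enol ether (acetal formation) masks the hydroxyl without any base, which matters because the lactone CH2 is at least as acidic as the phenol and would compete in a base-mediated alkylation.

Step 11
Reactants: 18 THP-protected ring B lactone; 8 5-fluoro-7-methoxy-2,2-dimethylchromane-6-carbonyl chloride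
Product: 20 5-O-methyl-5'-O-(tetrahydropyran-2-yl) Formosanatin D (racemic at the acetal carbon), via β-keto lactone 19 (not isolated)
Conditions: LiN(SiMe3)2 (2.2 equiv), THF, −78 °C; 8, −78 → 0 °C; then DMF, 90 °C (THF distilled off)
Reagents that add atoms: none
Why: LiN(SiMe3)2 turns lactone 18 into its 2-oxidobenzofuran enolate, which is acylated at C3 by the aroyl chloride 8 (crossed Claisen-type acylation); any enol ester formed at oxygen is carried over to carbon by enolate-catalysed acyl transfer, and the second equivalent of base drains the equilibrium as the stabilised β-keto lactone anion 19. On heating in DMF the lactone-derived enolate oxygen adds to C8a, ortho to the new ketone, and fluoride leaves through a Meisenheimer intermediate (intramolecular SNAr, addition–elimination), which forms O1–C8a after C3–C4. The closest known reaction type is the tandem C-acylation and fluoride displacement of active-methylene compounds with 2-fluorobenzoyl chlorides that gives chromones, 2-alkoxychromones and 4-quinolones. The pyranone closes as a six-membered ring by attack of oxygen on an aromatic carbon held close by the planar enolate, the ring gains pyrone aromaticity while LiF separates, and no stereocentre is formed. The step needs C- over O-acylation (secured by the thermodynamic sink just named), closure by the lactone oxygen and not the ketone oxygen (which could only give a four-membered ring), and loss of fluoride and not of the 5-OMe group that also sits ortho to the ketone (fluoride is by far the better leaving group in addition–elimination, and loss of methoxide would give the linear isomer). Both ether oxygens of ring A are meta to C8a and so put no electron density on the carbon under attack, and ring A carries no free phenol that could open the lactone toward a coumestan-type isomer.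

Step 12
Reactants: 20 5-O-methyl-5'-O-(tetrahydropyran-2-yl) Formosanatin D
Product: 21 Formosanatin D
Conditions: BCl3 (5 equiv), CH2Cl2, −78 → 0 °C; then aqueous NaHCO3
Reagents that add atoms: none
Why: Lewis-acid ether cleavage, in which BCl3 ionises the THP acetal at once and, chelated between the C4 carbonyl and the peri 5-OMe, delivers chloride to that methyl group only (chelation-controlled demethylation), should leave the unchelated chroman, chromene, furan and pyranone oxygens untouched at low temperature.

**Compound list**

1 | 3-fluoro-5-methoxyphenol | COc1cc(O)cc(F)c1 | starting material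
2 | 1-fluoro-3-methoxy-5-(methoxymethoxy)benzene | COCOc1cc(F)cc(OC)c1 | intermediate
3 | prenyl bromide (1-bromo-3-methylbut-2-ene) | CC(C)=CCBr | starting material
4 | 1-fluoro-5-methoxy-3-(methoxymethoxy)-2-(3-methylbut-2-en-1-yl)benzene | COCOc1cc(OC)cc(F)c1CC=C(C)C | intermediate
5 | 3-fluoro-5-methoxy-2-(3-methylbut-2-en-1-yl)phenol | COc1cc(O)c(CC=C(C)C)c(F)c1 | intermediate (not isolated)
6 | 5-fluoro-7-methoxy-2,2-dimethylchromane | COc1cc(F)c2CCC(C)(C)Oc2c1 | intermediate
7 | 5-fluoro-7-methoxy-2,2-dimethylchromane-6-carboxylic acid | COc1cc2OC(C)(C)CCc2c(F)c1C(=O)O | intermediate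
8 | 5-fluoro-7-methoxy-2,2-dimethylchromane-6-carbonyl chloride | COc1cc2OC(C)(C)CCc2c(F)c1C(=O)Cl | intermediate
9 | 2,5-dimethoxyphenol | COc1ccc(OC)c(O)c1 | starting material
10 | 3-chloro-3-methylbut-1-yne | CC(C)(Cl)C#C | starting material
11 | 1,4-dimethoxy-2-[(2-methylbut-3-yn-2-yl)oxy]benzene | COc1ccc(OC)c(OC(C)(C)C#C)c1 | intermediate
12 | 5,8-dimethoxy-2,2-dimethyl-2H-chromene | COc1ccc(OC)c2OC(C)(C)C=Cc12 | intermediate
13 | 2,2-dimethyl-2H-chromene-5,8-dione | CC1(C)C=CC2=C(O1)C(=O)C=CC2=O | intermediate
14 | tert-butyl[(1-methoxyethenyl)oxy]dimethylsilane | C=C(OC)O[Si](C)(C)C(C)(C)C | starting material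
15 | methyl 2-[8-(tert-butyldimethylsilyloxy)-5-hydroxy-2,2-dimethyl-2H-chromen-6-yl]acetate | COC(=O)Cc1cc(O[Si](C)(C)C(C)(C)C)c2OC(C)(C)C=Cc2c1O | intermediate (not isolated)
16 | methyl 2-(5,8-dihydroxy-2,2-dimethyl-2H-chromen-6-yl)acetate | COC(=O)Cc1cc(O)c2OC(C)(C)C=Cc2c1O | intermediate (not isolated)
17 | 5-hydroxybenzofuran-2(3H)-one fused at C6 (O) and C7 with a 2,2-dimethyl-2H-pyran | O=C1Cc2cc(O)c3OC(C)(C)C=Cc3c2O1 | intermediate
18 | 5-(tetrahydropyran-2-yloxy) derivative of 17, racemic | O=C1Cc2cc(OC4CCCCO4)c3OC(C)(C)C=Cc3c2O1 | intermediate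
19 | 3-(5-fluoro-7-methoxy-2,2-dimethylchromane-6-carbonyl) derivative of 18, present as its lithium enolate, keto form drawn | O=C1Oc2c(cc(OC3CCCCO3)c3OC(C)(C)C=Cc23)C1C(=O)c1c(F)c2CCC(C)(C)Oc2cc1OC | intermediate (not isolated)
20 | 5-O-methyl-5'-O-(tetrahydropyran-2-yl) Formosanatin D, racemic | O=c1c2c(OC)cc3OC(C)(C)CCc3c2oc2oc3c4C=CC(C)(C)Oc4c(OC5CCCCO5)cc3c12 | intermediate
21 | Formosanatin D | CC1(C)C=Cc2c(c(O)cc3c2oc2oc4c5c(cc(O)c4c(=O)c23)OC(C)(C)CC5)O1 | target

**Step count and risks**

Total steps: 12. Longest linear sequence: 7 steps (steps 6–10, 11, 12, or steps 1–5, 11, 12).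

Steps most likely to fail:

Step 11. The ambident lactone enolate may be acylated on oxygen by the hindered aroyl chloride, and the enol ester (or the strained β-keto lactone anion) may fragment or open faster than the acyl group reaches C3 and fluoride is displaced. The fallback sets out from 18 and 8 and returns at 20. It opens the lactone, so that a plain ester enolate is acylated and the furan ring is closed last.
- Methanolysis of 18 (K2CO3 cat., MeOH, 0 °C) should give methyl 2-[5-hydroxy-2,2-dimethyl-8-(tetrahydropyran-2-yloxy)-2H-chromen-6-yl]acetate F1.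
- Silylation (t-BuMe2SiCl, imidazole, DMF) gives its 5-O-silyl ether F2.
- The lithium enolate of F2 (LiN(SiMe3)2, 2.2 equiv, THF, −78 °C) is C-acylated by 8 in a crossed Claisen condensation to the β-keto ester F3.
- Cs2CO3 in DMF at 90 °C closes the pyranone through the ester carbonyl oxygen by fluoride displacement, giving the 2-methoxyisoflavone F4.
- Bu4NF in THF frees the 2'-phenoxide, which displaces methoxide from C2 by addition–elimination and so gives 20.

Step 9. Electron transfer from the electron-rich ketene silyl acetal to the quinone, redox exchange between adduct and unreacted quinone, or addition at C7 may take the place of clean conjugate addition at C6. The fallback sets out from 12 and 14 and returns at 16, hence at 17. It puts the two-carbon chain on the arene before the quinone stage.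
- Bromination of 12 (N-bromosuccinimide, MeCN, 0 °C) at C6, para to the ring oxygen, should give 6-bromo-5,8-dimethoxy-2,2-dimethyl-2H-chromene F5.
- Palladium-catalysed α-arylation of 14 (Pd(dba)2, P(t-Bu)3, ZnF2, DMF, 80 °C) gives methyl 2-(5,8-dimethoxy-2,2-dimethyl-2H-chromen-6-yl)acetate F6.
- (NH4)2Ce(NO3)6 in MeCN/H2O gives the quinone ester methyl 2-(2,2-dimethyl-5,8-dioxo-5,8-dihydro-2H-chromen-6-yl)acetate F7.
- Na2S2O4 in the work-up reduces F7 to 16, and p-TsOH in toluene closes 17 as in step 9.

Step 2. Lithiation may occur partly between fluorine and OMe, or LiF may be lost to an aryne before transmetalation, giving regioisomeric or scrambled prenyl arenes. The fallback sets out from 3 and returns at 6. It brings in the chroman oxygen by fluoride displacement on a symmetric arene, so no regiochemical choice remains.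
- Commercial 3,5-difluoroanisole F8 is lithiated between the two fluorines (n-BuLi, THF, −78 °C) and prenylated with 3 through the arylcopper (CuBr·SMe2) to 1,3-difluoro-5-methoxy-2-(3-methylbut-2-en-1-yl)benzene F9.
- Mukaiyama hydration (Co(acac)2 cat., PhSiH3, O2, i-PrOH) gives the tertiary alcohol 4-(2,6-difluoro-4-methoxyphenyl)-2-methylbutan-2-ol F10.
- KOt-Bu in DMF at 90 °C closes the chroman by intramolecular displacement of one of the two equivalent fluorines, giving 6.

**Further compounds**

F1 | step 11 | methyl 2-[5-hydroxy-2,2-dimethyl-8-(tetrahydropyran-2-yloxy)-2H-chromen-6-yl]acetate | COC(=O)Cc1cc(OC3CCCCO3)c2OC(C)(C)C=Cc2c1O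
F2 | step 11 | methyl 2-[5-(tert-butyldimethylsilyloxy)-2,2-dimethyl-8-(tetrahydropyran-2-yloxy)-2H-chromen-6-yl]acetate | COC(=O)Cc1cc(OC3CCCCO3)c2OC(C)(C)C=Cc2c1O[Si](C)(C)C(C)(C)C
F3 | step 11 | methyl 2-[5-(tert-butyldimethylsilyloxy)-2,2-dimethyl-8-(tetrahydropyran-2-yloxy)-2H-chromen-6-yl]-3-(5-fluoro-7-methoxy-2,2-dimethylchroman-6-yl)-3-oxopropanoate | COC(=O)C(C(=O)c1c(F)c2CCC(C)(C)Oc2cc1OC)c1cc(OC3CCCCO3)c2OC(C)(C)C=Cc2c1O[Si](C)(C)C(C)(C)C
F4 | step 11 | 2-methoxyisoflavone: 2,5-dimethoxy pyranone with the ring A chroman, bearing at C3 the ring B aryl with 2'-O-silyl and 5'-O-THP groups | COc1oc2c3CCC(C)(C)Oc3cc(OC)c2c(=O)c1-c1cc(OC3CCCCO3)c2OC(C)(C)C=Cc2c1O[Si](C)(C)C(C)(C)C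
F5 | step 9 | 6-bromo-5,8-dimethoxy-2,2-dimethyl-2H-chromene | CC1(C)C=Cc2c(OC)c(Br)cc(OC)c2O1
F6 | step 9 | methyl 2-(5,8-dimethoxy-2,2-dimethyl-2H-chromen-6-yl)acetate | COC(=O)Cc1cc(OC)c2OC(C)(C)C=Cc2c1OC
F7 | step 9 | methyl 2-(2,2-dimethyl-5,8-dioxo-5,8-dihydro-2H-chromen-6-yl)acetate | COC(=O)CC1=CC(=O)C2=C(C=CC(C)(C)O2)C1=O
F8 | step 2 | 3,5-difluoroanisole (purchased) | COc1cc(F)cc(F)c1
F9 | step 2 | 1,3-difluoro-5-methoxy-2-(3-methylbut-2-en-1-yl)benzene | COc1cc(F)c(CC=C(C)C)c(F)c1
F10 | step 2 | 4-(2,6-difluoro-4-methoxyphenyl)-2-methylbutan-2-ol | COc1cc(F)c(CCC(C)(C)O)c(F)c1
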